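## Retrosynthetic overview

1. Target ⇒ cut the C15=C5′ enol-lactone double bond: (13E)-6α,8α,18-trihydroxylabd-13-en-15-al plus the phosphorus ylide of the lactol carbon of 5-hydroxy-4-methylfuranone. The ylide is a masked acyl anion, so two carbonyl-level (normally electrophilic) carbons are joined.
2. Enal ⇒ (13E)-labd-13-ene-6α,8α,15,18-tetraol ⇒ one LiAlH4 reduction of an E-enoate that carries an 18,6α-lactone and an 8α,17-epoxide.
3. Enoate ⇒ Horner–Wadsworth–Emmons reaction on the C13 methyl ketone; 18,6α-lactone ⇒ 6α-OH-directed radical functionalisation of the 4α-methyl (C18), then RuO4.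
4. Epoxy hydroxy ketone ⇒ (+)-larixol by side-chain cleavage and α-face epoxidation of the 8(17)-alkene.
5. Ring order: rings A and B come intact from larixol; the temporary rings (8α,17-epoxide, then 6α,18-tetrahydrofuran → γ-lactone) are opened together in one reduction; the butenolide is bought as a ring and becomes the ylidene lactone in the last step.

Assumption: (+)-larixol is bought (catalogue diterpene; bulk source larch oleoresin); labdane numbering is used (C18 = 4α carbon, C19 = 4β methyl, C17 on C8, C16 on C13, C20 on C10).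

## Route

Step 1
Reactants: 1 (+)-larixol [(13S)-labda-8(17),14-diene-6α,13-diol]
Product: 2 6α-hydroxy-14,15-dinorlabd-8(17)-en-13-one
Conditions: KMnO4, acetone, 0 °C → rt
Reagents that add atoms: none
Why: Permanganate oxidative cleavage of the tertiary vinyl carbinol (dihydroxylation of the vinyl group, then C13–C14 glycol cleavage) gives the methyl ketone, because the monosubstituted vinyl group reacts much faster than the hindered 1,1-disubstituted 8(17)-alkene and the secondary 6α-OH is oxidised only slowly at 0 °C; no ring stereocentre is touched.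

Step 2
Reactants: 2 6α-hydroxy-14,15-dinorlabd-8(17)-en-13-one
Product: 3 8α,17-epoxy-6α-hydroxy-14,15-dinorlabdan-13-one
Conditions: mCPBA, CH2Cl2, 0 °C
Reagents that add atoms: mCPBA (3-chloroperoxybenzoic acid), OOC(=O)c1cccc(Cl)c1
Why: Prilezhaev epoxidation takes place on the α face of the exocyclic alkene, anti to the axial C10 methyl and syn to the homoallylic 6α-OH, which fixes C8 with oxygen α and the C17 methylene β.

Step 3
Reactants: 3 8α,17-epoxy-6α-hydroxy-14,15-dinorlabdan-13-one
Product: 6 6α,18:8α,17-diepoxy-14,15-dinorlabdan-13-one, via 6α-hypoiodite 4 (not isolated), via 18-iodo alcohol 5 (not isolated)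
Conditions: PhI(OAc)2, I2, cyclohexane, hν (visible), 25 °C
Reagents that add atoms: none
Why: Suárez hypoiodite reaction: the 6α-alkoxy radical abstracts hydrogen by 1,5-transfer from the equatorial 4α-methyl, which is syn-pentane related to the equatorial 6α-oxygen (O···C18 about 2.5 Å, against about 3.5 Å to C19 and over 4 Å to C20), the C18 radical is iodinated and the 6α-oxygen displaces iodide to close the tetrahydrofuran, so C4 becomes a stereocentre with the oxidised carbon α and the methyl β.

Step 4
Reactants: 6 6α,18:8α,17-diepoxy-14,15-dinorlabdan-13-one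
Product: 7 8α,17-epoxy-13-oxo-14,15-dinorlabdan-18,6α-olide
Conditions: RuCl3·xH2O (cat.), NaIO4, CCl4/MeCN/H2O, rt
Reagents that add atoms: sodium periodate NaIO4 (oxygen source, delivered through RuO4), [Na+].[O-]I(=O)(=O)=O
Why: RuO4 oxidation of a cyclic ether to the γ-lactone (Sharpless RuCl3/NaIO4 conditions) takes the accessible C18 methylene next to oxygen and not the axial C6–H, which is shielded by the C19 and C20 methyls, while the ketone and the epoxide tolerate the near-neutral medium.

Step 5
Reactants: 7 8α,17-epoxy-13-oxo-14,15-dinorlabdan-18,6α-olide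
Product: 8 ethyl (13E)-8α,17-epoxy-18-oxo-6α,18-epoxylabd-13-en-15-oate (18,6α-lactone E-enoate)
Conditions: (EtO)2P(O)CH2CO2Et, NaH, THF, 0 → 50 °C; chromatography to remove the 13Z isomer
Reagents that add atoms: triethyl phosphonoacetate, CCOC(=O)CP(=O)(OCC)OCC
Why: Horner–Wadsworth–Emmons olefination of the methyl ketone puts the ester anti to the larger CH2 chain (13E, expected about 5:1, minor Z isomer separated), and the lactone (no α-hydrogen) and the hindered epoxide are inert to the phosphonate anion.

Step 6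
Reactants: 8 ethyl (13E)-8α,17-epoxy-18-oxo-6α,18-epoxylabd-13-en-15-oate
Product: 9 (13E)-labd-13-ene-6α,8α,15,18-tetraol
Conditions: LiAlH4, THF, 0 °C → reflux; aqueous NaOH work-up
Reagents that add atoms: none
Why: One exhaustive LiAlH4 reduction does three jobs: 1,2-reduction of the enoate to the allylic alcohol, reduction of the lactone to the 6α,18-diol, and hydride opening of the epoxide at the primary C17, which leaves the 8α-oxygen in place and makes C17 the 8β-methyl (sclareol-type C8), with the 13E alkene untouched.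

Step 7
Reactants: 10 5-hydroxy-4-methylfuran-2(5H)-one (racemic lactol)
Product: 11 (3-methyl-5-oxo-2,5-dihydrofuran-2-yl)triphenylphosphonium bromide (racemic)
Conditions: PPh3·HBr, MeCN, 70 °C
Reagents that add atoms: triphenylphosphine hydrobromide, [Br-].[PH+](c1ccccc1)(c1ccccc1)c1ccccc1
Why: Acid-promoted substitution at the lactol carbon (ionisation of the pseudo-acid hydroxyl by HBr and capture by PPh3, the same phosphonium salt formation that converts 2-formylbenzoic acid into the phthalidyl salt) gives the salt, whose single stereocentre is racemic and is erased in step 8.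

Step 8
Reactants: 9 (13E)-labd-13-ene-6α,8α,15,18-tetraol; 11 (3-methyl-5-oxo-2,5-dihydrofuran-2-yl)triphenylphosphonium bromide
Product: 14 target CNP0126806.1 (13E,15Z)-ylidene butenolide, via enal 12 (not isolated), via phosphorus ylide 13 (not isolated)
Conditions: MnO2, CH2Cl2, rt; then 11, Et3N, rt → 40 °C (same pot, dark)
Reagents that add atoms: none
Why: Proposed new method: tandem allylic oxidation–Wittig olefination in which MnO2 oxidises only the allylic C15 alcohol of the unprotected tetraol and the ylide from 11 then acts as a masked acyl anion (the lactol carbon, electrophilic in 10, is made nucleophilic by phosphorus and by the aromatic 2-oxidofuran resonance form) that attacks the aldehyde carbon C15 and, by loss of Ph3PO, forms the C15=C5′ enol-lactone double bond; the closest known reactions are Wittig olefinations with phthalid-3-yl and tetrahydropyran-2-yl triphenylphosphonium ylides and in situ MnO2 oxidation–Wittig sequences with stabilised ylides; the 15Z geometry is expected because addition of the stabilised ylide is reversible and the E isomer would clash with the ring 4-methyl, while the 13E geometry is carried through unchanged.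

## Compound list

1 | (+)-larixol, (13S)-labda-8(17),14-diene-6α,13-diol | C=C[C@@](C)(O)CC[C@@H]1[C@@]2(C)CCCC(C)(C)[C@@H]2[C@@H](O)CC1=C | starting material
2 | 6α-hydroxy-14,15-dinorlabd-8(17)-en-13-one | CC(=O)CC[C@@H]1[C@@]2(C)CCCC(C)(C)[C@@H]2[C@@H](O)CC1=C | intermediate
3 | 8α,17-epoxy-6α-hydroxy-14,15-dinorlabdan-13-one | CC(=O)CC[C@@H]1[C@@]2(C)CCCC(C)(C)[C@@H]2[C@@H](O)C[C@@]1(C3)O3 | intermediate
4 | 8α,17-epoxy-6α-(iodooxy)-14,15-dinorlabdan-13-one (6α-hypoiodite, not isolated) | CC(=O)CC[C@@H]1[C@@]2(C)CCCC(C)(C)[C@@H]2[C@@H](OI)C[C@@]1(C3)O3 | intermediate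
5 | 8α,17-epoxy-6α-hydroxy-18-iodo-14,15-dinorlabdan-13-one (not isolated) | CC(=O)CC[C@@H]1[C@@]2(C)CCC[C@@](C)(CI)[C@@H]2[C@@H](O)C[C@@]1(C3)O3 | intermediate
6 | 6α,18:8α,17-diepoxy-14,15-dinorlabdan-13-one | CC(=O)CC[C@@H]1[C@@]2(C)CCC[C@@](C)(CO3)[C@@H]2[C@@H]3C[C@@]1(C4)O4 | intermediate
7 | 8α,17-epoxy-13-oxo-14,15-dinorlabdan-18,6α-olide | CC(=O)CC[C@@H]1[C@@]2(C)CCC[C@@](C)(C(=O)O3)[C@@H]2[C@@H]3C[C@@]1(C4)O4 | intermediate
8 | ethyl (13E)-8α,17-epoxy-18-oxo-6α,18-epoxylabd-13-en-15-oate | CCOC(=O)/C=C(\C)CC[C@@H]1[C@@]2(C)CCC[C@@](C)(C(=O)O3)[C@@H]2[C@@H]3C[C@@]1(C4)O4 | intermediate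
9 | (13E)-labd-13-ene-6α,8α,15,18-tetraol | OC/C=C(\C)CC[C@@H]1[C@@]2(C)CCC[C@@](C)(CO)[C@@H]2[C@@H](O)C[C@@]1(C)O | intermediate
10 | 5-hydroxy-4-methylfuran-2(5H)-one (racemic) | CC1=CC(=O)OC1O | starting material
11 | (3-methyl-5-oxo-2,5-dihydrofuran-2-yl)triphenylphosphonium bromide (racemic) | CC1=CC(=O)OC1[P+](c1ccccc1)(c1ccccc1)c1ccccc1.[Br-] | intermediate
12 | (13E)-6α,8α,18-trihydroxylabd-13-en-15-al (not isolated) | O=C/C=C(\C)CC[C@@H]1[C@@]2(C)CCC[C@@](C)(CO)[C@@H]2[C@@H](O)C[C@@]1(C)O | intermediate
13 | 4-methyl-5-(triphenyl-λ5-phosphanylidene)furan-2(5H)-one (ylide, not isolated) | CC1=CC(=O)OC1=P(c1ccccc1)(c1ccccc1)c1ccccc1 | intermediate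
14 | CNP0126806.1, (5Z)-4-methyl-5-ylidenefuran-2(5H)-one joined through C15 to the (13E)-labd-13-ene-6α,8α,18-triol skeleton | CC1=CC(=O)O/C1=C\C=C(/C)CC[C@@H]1[C@@]2(C)CCC[C@@](C)(CO)[C@@H]2[C@@H](O)C[C@@]1(C)O | target

## Step count and risks

Total step count: 8. Longest linear sequence: 7 (steps 1–6 and 8).

**Risk 1, step 3 (remote C18 functionalisation; its fallback also replaces step 4).** The 6α-alkoxy radical may fragment, or the iodine reagents may attack the epoxide. The fallback reaches the same C18–H by a Barton nitrite photolysis, which uses no iodine or oxidant and delivers C18 at the aldehyde level. It sets out from 3: NOCl in pyridine at −20 °C gives the 6α-nitrite ester F1. Photolysis (Hg lamp, Pyrex, benzene, 10 °C) and warming in iPrOH give the 6α-hydroxy-18-aldoxime F2. Aqueous NaHSO3 followed by dilute acid frees the 18-aldehyde, which closes on the 6α-hydroxyl as the 18,6α-lactol F3. Ag2CO3 on Celite in refluxing benzene oxidises F3 to lactone 7, where the route is rejoined.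

**Risk 2, step 5 (13E selectivity of the olefination).** If the E/Z ratio or the separation is poor, the alkene is built by stereospecific syn-carbometalation instead. The fallback sets out from 7: LiN(iPr)2 at −78 °C and ClP(O)(OEt)2 give the kinetic enol diethyl phosphate F4 in the flask, and more LiN(iPr)2 (−78 → 0 °C) eliminates it to the terminal alkyne lactone F5. LiAlH4 reduces lactone and epoxide to 15,16-dinorlabd-13-yne-6α,8α,18-triol F6. AlMe3 with Cp2ZrCl2 (cat.) in CH2Cl2 adds methyl and aluminium syn across the alkyne to give the (E)-alkenylalane F7, with the three hydroxyls held as dimethylaluminium alkoxides. n-BuLi and then paraformaldehyde convert F7 into tetraol 9 as a single alkene isomer, where the route is rejoined.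

**Risk 3, step 8 (key olefination).** The ylide may be too stabilised to engage the hindered enal, or the one-pot oxidation may interfere. The fallback separates the two events and uses a sulfur-based acyl anion equivalent in a Julia–Kocienski olefination, which is driven by irreversible loss of SO2. It sets out from 9 and 10: MnO2 alone gives enal 12, which is now isolated. Lactol 10 and 2-mercaptobenzothiazole (TsOH, toluene, reflux) give 5-(1,3-benzothiazol-2-ylsulfanyl)-4-methylfuran-2(5H)-one F8, and mCPBA oxidises it to 5-(1,3-benzothiazol-2-ylsulfonyl)-4-methylfuran-2(5H)-one F9. DBU in THF (−20 °C → rt) with 12 and F9 gives 14 directly, where the route is rejoined.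

## Further compounds

F1 | step 3 | 8α,17-epoxy-13-oxo-14,15-dinorlabdan-6α-yl nitrite | CC(=O)CC[C@@H]1[C@@]2(C)CCCC(C)(C)[C@@H]2[C@@H](ON=O)C[C@@]1(C3)O3
F2 | step 3 | 8α,17-epoxy-6α-hydroxy-13-oxo-14,15-dinorlabdan-18-al (E)-oxime | CC(=O)CC[C@@H]1[C@@]2(C)CCC[C@@](C)(/C=N/O)[C@@H]2[C@@H](O)C[C@@]1(C3)O3
F3 | step 3 | 6α,18:8α,17-diepoxy-18-hydroxy-14,15-dinorlabdan-13-one (lactol, anomeric mixture) | CC(=O)CC[C@@H]1[C@@]2(C)CCC[C@@](C)(C(O)O3)[C@@H]2[C@@H]3C[C@@]1(C4)O4
F4 | step 5 | diethyl enol phosphate of 7 at C13 (terminal enol) | C=C(OP(=O)(OCC)OCC)CC[C@@H]1[C@@]2(C)CCC[C@@](C)(C(=O)O3)[C@@H]2[C@@H]3C[C@@]1(C4)O4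
F5 | step 5 | 8α,17-epoxy-15,16-dinorlabd-13-yn-18,6α-olide | C#CCC[C@@H]1[C@@]2(C)CCC[C@@](C)(C(=O)O3)[C@@H]2[C@@H]3C[C@@]1(C4)O4
F6 | step 5 | 15,16-dinorlabd-13-yne-6α,8α,18-triol | C#CCC[C@@H]1[C@@]2(C)CCC[C@@](C)(CO)[C@@H]2[C@@H](O)C[C@@]1(C)O
F7 | step 5 | (13E)-14-(dimethylalumanyl)-15-norlabd-13-ene-6α,8α,18-triol tris(dimethylaluminium) alkoxide | C[Al](C)/C=C(\C)CC[C@@H]1[C@@]2(C)CCC[C@@](C)(CO[Al](C)C)[C@@H]2[C@@H](O[Al](C)C)C[C@@]1(C)O[Al](C)C
F8 | step 8 | 5-(1,3-benzothiazol-2-ylsulfanyl)-4-methylfuran-2(5H)-one (racemic) | CC1=CC(=O)OC1Sc1nc2ccccc2s1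
F9 | step 8 | 5-(1,3-benzothiazol-2-ylsulfonyl)-4-methylfuran-2(5H)-one (racemic) | CC1=CC(=O)OC1S(=O)(=O)c1nc2ccccc2s1
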